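**Retrosynthetic overview**
1. Units: guaiacyl D – ring C (outer dihydrobenzofuran) – unit C – ring B (inner dihydrobenzofuran) – unit B – all-cis tetrahydrofuran – benzyl unit A. Rings are formed in the order ring B, ring C, tetrahydrofuran.
2. Tetrahydrofuran: Williamson closure (O7–C9') of a 1,4-diol made by a magnesium-catalysed anti-aldol of trimer aldehyde 15 with (R)-benzylsuccinate imide 21 (Stobbe condensation, asymmetric hydrogenation).
3. Aldehyde 15: oxidative cleavage of the cinnamyl arm of the bis(dihydrobenzofuran) trimer; this arm is the disposable side chain of the monomer that served as unit B.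
4. Ring C (key step): oxidative [3+2] cross-coupling of the phenol of dimer 10 with N-feruloyl (2S)-sultam 8. Ring B comes from the same reaction run as a dehydrodimerization of two molecules of the antipodal amide 5, so mirror-image sultams set the opposite configurations of the two rings.
5. Enabling feature: the free guaiacyl OH (O-4) of unit C has an unsubstituted ortho carbon (C-5) beside it, and unit D is an (E)-4-hydroxycinnamoyl group whose phenoxyl radical carries spin at C8 and, once coupled, is a quinone methide electrophilic at C7.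

Key step: step 5

Remarks and assumptions
- Locants C7, C8, C9, C7', C8', C9' follow lignan usage for the tetrahydrofuran unit: C7 carries the aryl group, C8 the hydroxymethyl carbon C9, C8' the benzyl carbon C7', and C9' is the ring CH2.
- Stoichiometry of step 4: two molecules of 5 and one formula unit of Ag2O give one molecule of 10, two silver atoms and water. One molecule of 5 reacts through C8 and C7, the other through C5 and O4.
- Assumption: C8–C5 bond formation follows the usual Cα-re topicity of N-enoyl (2R)-bornane-10,2-sultams, so amide 5 leads to the 2R ring B and amide 8 to the 2S ring C; if the sense is the reverse, sultams 3 and 6 are exchanged with no other change.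
- Assumption: the (S,S) antipode of Et-DuPHOS delivers the R acid in step 10; otherwise the (R,R) ligand is used.

Step 1
Reactants: 1 (E)-4-acetoxy-3-methoxycinnamic acid
Product: 2 (E)-4-acetoxy-3-methoxycinnamoyl chloride
Conditions: (COCl)2, DMF (cat.), CH2Cl2, 0 °C to rt
Reagents that add atoms: oxalyl chloride, ClC(=O)C(=O)Cl
Why: Acid chloride formation under Vilsmeier catalysis; the aryl acetate and the E-alkene are inert.

Step 2
Reactants: 2 (E)-4-acetoxy-3-methoxycinnamoyl chloride; 3 (1S)-(−)-2,10-camphorsultam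
Product: 5 N-feruloyl-(2R)-bornane-10,2-sultam, via O-acetyl amide 4 (not isolated)
Conditions: 3, NaH, toluene, 0 °C, added to 2; then pyrrolidine (1.1 equiv), 0 °C
Reagents that add atoms: none
Why: N-acylation of the sodium salt of the sultam by the acid chloride, then chemoselective aminolysis of the aryl acetate, which is far more electrophilic than the N-enoyl sultam, should free the phenol needed for coupling.

Step 3
Reactants: 2 (E)-4-acetoxy-3-methoxycinnamoyl chloride; 6 (1R)-(+)-2,10-camphorsultam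
Product: 8 N-feruloyl-(2S)-bornane-10,2-sultam, via O-acetyl amide 7 (not isolated)
Conditions: 6, NaH, toluene, 0 °C, added to 2; then pyrrolidine (1.1 equiv), 0 °C
Reagents that add atoms: none
Why: Same N-acylation and acetate aminolysis as step 2, with the antipodal auxiliary.

Step 4
Reactants: 5 N-feruloyl-(2R)-bornane-10,2-sultam (two molecules per molecule of product)
Product: 10 bis-sultam β-5 dehydrodimer (ring B formed), via quinone methide 9 (not isolated)
Conditions: Ag2O (0.6 equiv relative to 5), dry CH2Cl2, rt, dark; stopped before full conversion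
Reagents that add atoms: second molecule of feruloyl sultam 5, COc1cc(/C=C/C(=O)N2[C@@H]3C[C@H]4CC[C@]3(CS2(=O)=O)C4(C)C)ccc1O
Why: Biomimetic oxidative β-5 dehydrodimerization of a ferulic amide, in which two phenoxyl radicals of 5 couple C8 of one to C5 of the other, the dienone re-aromatizes and the phenol adds 5-exo-trig to the quinone methide; the sultam shields one face of the C8 radical centre and so sets C3, C2 follows as the trans isomer on ring closure, and the minor diastereomer should be removable by chromatography or crystallization.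

Step 5
Reactants: 10 bis-sultam β-5 dehydrodimer; 8 N-feruloyl-(2S)-bornane-10,2-sultam
Product: 12 tris-sultam trimer bearing rings B plus C, via quinone methide 11 (not isolated)
Conditions: Ag2O (3 equiv), dry CH2Cl2, rt, dark; 8 (2.5 equiv) added by syringe pump over 10 h
Reagents that add atoms: none
Why: Ag2O oxidizes both phenols to phenoxyl radicals; the radical of 8, whose spin is delocalized through the C7=C8 bond to C8, couples at C8 with the unsubstituted ortho carbon C5 of the guaiacyl radical of 10, the dienone re-aromatizes to quinone methide phenol 11, and the phenolic oxygen adds to C7 of the quinone methide. The closest known reactions are the Ag2O dehydrodimerization of ferulic acid derivatives to β-5 dihydrobenzofurans, its camphorsultam-controlled variant (step 4), and the oxidative cross-coupling of a hydroxycinnamyl radical with a guaiacyl end group in sesquilignan and lignin-model chemistry. The single ring formed, ring C, closes by a 5-exo-trig oxa-Michael (1,6) addition. C3 of the new ring is set in the C–C coupling by the (2S)-sultam, which blocks one face of the C8 radical centre, and C2 is set in the ring closure with the aryl group trans to the C3 acyl group; the stereocentres of 10 are remote and play no part. The step needs cross- over homo-coupling and C5–C8 over O4–C8 coupling: 8 is added slowly so that its radical meets mainly the radical of 10, the phenolic ring of 10 has only O4 and C5 open (C1 and C3 are substituted and the enoyl arm sits on an etherified ring), and only the C5 adduct has an internal phenol that traps the quinone methide irreversibly.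

Step 6
Reactants: 12 tris-sultam trimer
Product: 13 trimer tetraol (phenol, two hydroxymethyl groups, cinnamyl alcohol)
Conditions: LiAlH4 (excess), THF, −20 °C to 0 °C; aq. NaOH work-up
Reagents that add atoms: none
Why: Reductive cleavage of N-acyl sultams by LiAlH4 should release the primary alcohols without touching the α-stereocentres, and the enoyl sultam should undergo 1,2-reduction to the cinnamyl alcohol, as in the conversion of ferulate dehydrodimers into dehydrodiconiferyl alcohol.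

Step 7
Reactants: 13 trimer tetraol
Product: 14 tetrakis(triisopropylsilyl) ether
Conditions: TIPSCl (6 equiv), imidazole, DMAP (cat.), DMF, rt
Reagents that add atoms: chlorotriisopropylsilane, CC(C)[Si](Cl)(C(C)C)C(C)C
Why: Imidazole-promoted silylation of the phenol and the three primary alcohols; no stereocentre is touched.

Step 8
Reactants: 14 tetrakis(triisopropylsilyl) ether
Product: 15 trimer aldehyde
Conditions: OsO4 (2 mol %), NaIO4 (4 equiv), 2,6-lutidine, dioxane–H2O, rt
Reagents that add atoms: sodium periodate, [Na+].[O-]I(=O)(=O)=O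
Why: Lemieux–Johnson cleavage (catalytic dihydroxylation, periodate glycol cleavage) of the only alkene cuts the cinnamyl arm back to the aryl aldehyde, with 2,6-lutidine suppressing over-oxidation.

Step 9
Reactants: 16 4-benzyloxy-3-methoxybenzaldehyde; 17 di-tert-butyl succinate
Product: 18 (E)-4-(4-benzyloxy-3-methoxyphenyl)-3-(tert-butoxycarbonyl)but-3-enoic acid
Conditions: KOtBu, tBuOH, reflux; then aq. HCl
Reagents that add atoms: none
Why: Stobbe condensation, which should give the E half-ester with the free acid on the CH2 arm through lactonization and eliminative ring opening.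

Step 10
Reactants: 18 Stobbe half-ester
Product: 19 (R)-4-(4-benzyloxy-3-methoxyphenyl)-3-(tert-butoxycarbonyl)butanoic acid
Conditions: H2 (5 bar), [Rh(cod)((S,S)-Et-DuPHOS)]OTf (0.5 mol %), NaOMe (10 mol %), MeOH, rt
Reagents that add atoms: none
Why: Carboxylate-directed rhodium-catalysed asymmetric hydrogenation of an itaconate half-ester sets C8' (R) by catalyst control, and the homogeneous catalyst leaves the benzyl ether intact.

Step 11
Reactants: 19 (R)-acid; 20 (R)-4-benzyl-2-oxazolidinone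
Product: 21 N-acyl oxazolidinone (imide)
Conditions: DCC, DMAP (cat.), CH2Cl2, 0 °C to rt
Reagents that add atoms: none
Why: Steglich-type N-acylation puts the auxiliary on the CH2CO2H arm, and the α-branched tert-butyl ester is untouched.

Step 12
Reactants: 21 imide; 15 trimer aldehyde
Product: 22 anti-aldol adduct as its trimethylsilyl ether
Conditions: MgCl2 (0.3 equiv), Et3N, TMSCl, EtOAc, rt
Reagents that add atoms: chlorotrimethylsilane, C[Si](C)(C)Cl
Why: Magnesium-halide-catalysed anti-aldol of an N-acyl oxazolidinone (Evans anti-aldol), in which soft enolization gives the chelated Z-enolate of the imide only, the aromatic aldehyde adds to the enolate face opposite the benzyl group through a boat transition state, and silylation makes the addition irreversible, so the (R)-auxiliary should set C8 and C7 in the anti sense while C8' is a spectator.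

Step 13
Reactants: 22 silylated anti-aldol adduct
Product: 23 1,3-diol tert-butyl ester
Conditions: LiBH4, MeOH (3 equiv), THF, 0 °C; then aq. citric acid
Reagents that add atoms: none
Why: Reductive removal of the auxiliary, LiBH4 reducing the N-acyl oxazolidinone chemoselectively beside the hindered tert-butyl ester, and the mildly acidic work-up hydrolyses the trimethylsilyl ether.

Step 14
Reactants: 23 1,3-diol tert-butyl ester
Product: 24 C9 triisopropylsilyl ether
Conditions: TIPSCl (1.2 equiv), imidazole, CH2Cl2, 0 °C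
Reagents that add atoms: chlorotriisopropylsilane, CC(C)[Si](Cl)(C(C)C)C(C)C
Why: Selective silylation of the primary alcohol over the hindered secondary benzylic alcohol marks C9–O before C9' is reduced.

Step 15
Reactants: 24 C9 triisopropylsilyl ether
Product: 25 1,4-diol (C7–OH, C9'–OH)
Conditions: LiAlH4, THF, 0 °C
Reagents that add atoms: none
Why: Hydride reduction of the tert-butyl ester to the primary C9' alcohol, with no stereocentre affected.

Step 16
Reactants: 25 1,4-diol
Product: 27 fully protected tetramer, via primary tosylate 26 (not isolated)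
Conditions: TsCl (1.05 equiv), Et3N, DMAP (cat.), CH2Cl2, 0 °C; then NaH, THF, 0 °C to rt
Reagents that add atoms: none
Why: Selective tosylation of the primary alcohol and intramolecular Williamson etherification (5-exo-tet) by the C7 alkoxide close the tetrahydrofuran with retention at all three centres, so the anti-aldol relationship becomes 7,8-cis and the all-cis ring results, with O9 blocked by the bulky silyl group.

Step 17
Reactants: 27 fully protected tetramer
Product: 28 O-benzyl tetramer (all silyl groups removed)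
Conditions: TBAF (6 equiv), AcOH (6 equiv), THF, rt
Reagents that add atoms: none
Why: Fluoride-mediated desilylation, buffered so that the phenoxide is not exposed to air as the free anion and the benzylic ethers see neither acid nor strong base.

Step 18
Reactants: 28 O-benzyl tetramer
Product: 29 target CNP0395728.1
Conditions: H2 (1 atm), Pd/C (10 %), EtOAc–MeOH, rt, monitored closely
Reagents that add atoms: none
Why: Hydrogenolysis of the aryl benzyl ether, which under neutral conditions at 1 atm should cleave much faster than the ring benzylic C–O bonds of the dihydrobenzofurans and the tetrahydrofuran.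

**Compound list**
1 | (E)-4-acetoxy-3-methoxycinnamic acid | COc1cc(/C=C/C(=O)O)ccc1OC(C)=O | starting material
2 | (E)-4-acetoxy-3-methoxycinnamoyl chloride | COc1cc(/C=C/C(=O)Cl)ccc1OC(C)=O | intermediate
3 | (1S)-(−)-2,10-camphorsultam, (2R)-bornane-10,2-sultam | N1[C@@H]2C[C@H]3CC[C@]2(CS1(=O)=O)C3(C)C | starting material
4 | N-[(E)-4-acetoxy-3-methoxycinnamoyl]-(2R)-bornane-10,2-sultam (formed in situ) | COc1cc(/C=C/C(=O)N2[C@@H]3C[C@H]4CC[C@]3(CS2(=O)=O)C4(C)C)ccc1OC(C)=O | intermediate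
5 | N-[(E)-4-hydroxy-3-methoxycinnamoyl]-(2R)-bornane-10,2-sultam | COc1cc(/C=C/C(=O)N2[C@@H]3C[C@H]4CC[C@]3(CS2(=O)=O)C4(C)C)ccc1O | intermediate
6 | (1R)-(+)-2,10-camphorsultam, (2S)-bornane-10,2-sultam | N1[C@H]2C[C@@H]3CC[C@@]2(CS1(=O)=O)C3(C)C | starting material
7 | N-[(E)-4-acetoxy-3-methoxycinnamoyl]-(2S)-bornane-10,2-sultam (formed in situ) | COc1cc(/C=C/C(=O)N2[C@H]3C[C@@H]4CC[C@@]3(CS2(=O)=O)C4(C)C)ccc1OC(C)=O | intermediate
8 | N-[(E)-4-hydroxy-3-methoxycinnamoyl]-(2S)-bornane-10,2-sultam | COc1cc(/C=C/C(=O)N2[C@H]3C[C@@H]4CC[C@@]3(CS2(=O)=O)C4(C)C)ccc1O | intermediate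
9 | quinone methide phenol from C8–C5' coupling of two molecules of 5 (formed in situ; either geometry at the exocyclic double bond) | O=C(/C=C/c1cc(OC)c(O)c(c1)[C@@H](C(=O)N2[C@@H]3C[C@H]4CC[C@]3(CS2(=O)=O)C4(C)C)C=C2C=CC(=O)C(OC)=C2)N1[C@@H]2C[C@H]3CC[C@]2(CS1(=O)=O)C3(C)C | intermediate
10 | (2R,3R)-trans-2-(4-hydroxy-3-methoxyphenyl)-7-methoxy-2,3-dihydrobenzofuran with the (2R)-bornane-10,2-sultam N-carbonyl group at C3 and the (E)-3-oxo-3-[(2R)-bornane-10,2-sultam-N-yl]prop-1-enyl arm at C5 | O=C(/C=C/c1cc(OC)c2c(c1)[C@@H](C(=O)N3[C@@H]4C[C@H]5CC[C@]4(CS3(=O)=O)C5(C)C)[C@H](c3ccc(O)c(OC)c3)O2)N1[C@@H]2C[C@H]3CC[C@]2(CS1(=O)=O)C3(C)C | intermediate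
11 | quinone methide phenol from C8–C5 coupling of 8 with 10 (formed in situ; either geometry at the exocyclic double bond) | O=C(/C=C/c1cc(OC)c2c(c1)[C@@H](C(=O)N3[C@@H]4C[C@H]5CC[C@]4(CS3(=O)=O)C5(C)C)[C@H](c3cc(OC)c(O)c(c3)[C@H](C(=O)N4[C@H]5C[C@@H]6CC[C@@]5(CS4(=O)=O)C6(C)C)C=C4C=CC(=O)C(OC)=C4)O2)N1[C@@H]2C[C@H]3CC[C@]2(CS1(=O)=O)C3(C)C | intermediate
12 | trimer: 10 in which the 2-aryl group is a (2S,3S)-trans-2-(4-hydroxy-3-methoxyphenyl)-7-methoxy-2,3-dihydrobenzofuran-5-yl group carrying the (2S)-bornane-10,2-sultam N-carbonyl group at its C3 | O=C(/C=C/c1cc(OC)c2c(c1)[C@@H](C(=O)N3[C@@H]4C[C@H]5CC[C@]4(CS3(=O)=O)C5(C)C)[C@H](c3cc(OC)c4c(c3)[C@H](C(=O)N5[C@H]6C[C@@H]7CC[C@@]6(CS5(=O)=O)C7(C)C)[C@@H](c5ccc(O)c(OC)c5)O4)O2)N1[C@@H]2C[C@H]3CC[C@]2(CS1(=O)=O)C3(C)C | intermediate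
13 | (E)-3-{(2R,3S)-3-(hydroxymethyl)-2-[(2S,3R)-2-(4-hydroxy-3-methoxyphenyl)-3-(hydroxymethyl)-7-methoxy-2,3-dihydrobenzofuran-5-yl]-7-methoxy-2,3-dihydrobenzofuran-5-yl}prop-2-en-1-ol | OC/C=C/c1cc(OC)c2c(c1)[C@@H](CO)[C@H](c3cc(OC)c4c(c3)[C@H](CO)[C@@H](c5ccc(O)c(OC)c5)O4)O2 | intermediate
14 | tetrakis(triisopropylsilyl) ether of 13 (phenol and three primary alcohols) | CC(C)[Si](C(C)C)(C(C)C)OC/C=C/c1cc(OC)c2c(c1)[C@@H](CO[Si](C(C)C)(C(C)C)C(C)C)[C@H](c3cc(OC)c4c(c3)[C@H](CO[Si](C(C)C)(C(C)C)C(C)C)[C@@H](c5ccc(O[Si](C(C)C)(C(C)C)C(C)C)c(OC)c5)O4)O2 | intermediate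
15 | (2R,3S)-7-methoxy-3-(triisopropylsilyloxymethyl)-2-[(2S,3R)-7-methoxy-2-(3-methoxy-4-triisopropylsilyloxyphenyl)-3-(triisopropylsilyloxymethyl)-2,3-dihydrobenzofuran-5-yl]-2,3-dihydrobenzofuran-5-carbaldehyde | O=Cc1cc(OC)c2c(c1)[C@@H](CO[Si](C(C)C)(C(C)C)C(C)C)[C@H](c3cc(OC)c4c(c3)[C@H](CO[Si](C(C)C)(C(C)C)C(C)C)[C@@H](c5ccc(O[Si](C(C)C)(C(C)C)C(C)C)c(OC)c5)O4)O2 | intermediate
16 | 4-benzyloxy-3-methoxybenzaldehyde | COc1cc(C=O)ccc1OCc1ccccc1 | starting material
17 | di-tert-butyl succinate | CC(C)(C)OC(=O)CCC(=O)OC(C)(C)C | starting material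
18 | (E)-4-(4-benzyloxy-3-methoxyphenyl)-3-(tert-butoxycarbonyl)but-3-enoic acid | COc1cc(/C=C(\CC(=O)O)C(=O)OC(C)(C)C)ccc1OCc1ccccc1 | intermediate
19 | (R)-4-(4-benzyloxy-3-methoxyphenyl)-3-(tert-butoxycarbonyl)butanoic acid | COc1cc(C[C@H](CC(=O)O)C(=O)OC(C)(C)C)ccc1OCc1ccccc1 | intermediate
20 | (R)-4-benzyl-2-oxazolidinone | O=C1N[C@H](Cc2ccccc2)CO1 | starting material
21 | tert-butyl (R)-2-(4-benzyloxy-3-methoxybenzyl)-4-[(R)-4-benzyl-2-oxooxazolidin-3-yl]-4-oxobutanoate | COc1cc(C[C@H](CC(=O)N2[C@H](Cc3ccccc3)COC2=O)C(=O)OC(C)(C)C)ccc1OCc1ccccc1 | intermediate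
22 | anti-aldol adduct of 21 and 15 as trimethylsilyl ether, (7R,8S,8'R) with the imide at C9 and the tert-butyl ester at C9' | COc1cc(C[C@H]([C@H](C(=O)N2[C@H](Cc3ccccc3)COC2=O)[C@@H](O[Si](C)(C)C)c4cc(OC)c5c(c4)[C@@H](CO[Si](C(C)C)(C(C)C)C(C)C)[C@H](c6cc(OC)c7c(c6)[C@H](CO[Si](C(C)C)(C(C)C)C(C)C)[C@@H](c8ccc(O[Si](C(C)C)(C(C)C)C(C)C)c(OC)c8)O7)O5)C(=O)OC(C)(C)C)ccc1OCc1ccccc1 | intermediate
23 | (7R,8R,8'R) 1,3-diol: C7–OH and C9–OH free, tert-butyl ester at C9' | COc1cc(C[C@H]([C@H](CO)[C@@H](O)c2cc(OC)c3c(c2)[C@@H](CO[Si](C(C)C)(C(C)C)C(C)C)[C@H](c4cc(OC)c5c(c4)[C@H](CO[Si](C(C)C)(C(C)C)C(C)C)[C@@H](c6ccc(O[Si](C(C)C)(C(C)C)C(C)C)c(OC)c6)O5)O3)C(=O)OC(C)(C)C)ccc1OCc1ccccc1 | intermediate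
24 | (7R,8R,8'R) C9 triisopropylsilyl ether of 23 | COc1cc(C[C@H]([C@H](CO[Si](C(C)C)(C(C)C)C(C)C)[C@@H](O)c2cc(OC)c3c(c2)[C@@H](CO[Si](C(C)C)(C(C)C)C(C)C)[C@H](c4cc(OC)c5c(c4)[C@H](CO[Si](C(C)C)(C(C)C)C(C)C)[C@@H](c6ccc(O[Si](C(C)C)(C(C)C)C(C)C)c(OC)c6)O5)O3)C(=O)OC(C)(C)C)ccc1OCc1ccccc1 | intermediate
25 | (7R,8R,8'R) 1,4-diol: C7–OH and C9'–OH free, C9–O silylated | COc1cc(C[C@H]([C@H](CO[Si](C(C)C)(C(C)C)C(C)C)[C@@H](O)c2cc(OC)c3c(c2)[C@@H](CO[Si](C(C)C)(C(C)C)C(C)C)[C@H](c4cc(OC)c5c(c4)[C@H](CO[Si](C(C)C)(C(C)C)C(C)C)[C@@H](c6ccc(O[Si](C(C)C)(C(C)C)C(C)C)c(OC)c6)O5)O3)CO)ccc1OCc1ccccc1 | intermediate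
26 | C9' primary tosylate of 25 (formed in situ) | COc1cc(C[C@H]([C@H](CO[Si](C(C)C)(C(C)C)C(C)C)[C@@H](O)c2cc(OC)c3c(c2)[C@@H](CO[Si](C(C)C)(C(C)C)C(C)C)[C@H](c4cc(OC)c5c(c4)[C@H](CO[Si](C(C)C)(C(C)C)C(C)C)[C@@H](c6ccc(O[Si](C(C)C)(C(C)C)C(C)C)c(OC)c6)O5)O3)COS(=O)(=O)c2ccc(C)cc2)ccc1OCc1ccccc1 | intermediate
27 | fully protected tetramer: (2R,3R,4R)-all-cis tetrahydrofuran, four triisopropylsilyl ethers, one benzyl ether | COc1cc(C[C@H]2CO[C@@H](c3cc(OC)c4c(c3)[C@@H](CO[Si](C(C)C)(C(C)C)C(C)C)[C@H](c3cc(OC)c5c(c3)[C@H](CO[Si](C(C)C)(C(C)C)C(C)C)[C@@H](c3ccc(O[Si](C(C)C)(C(C)C)C(C)C)c(OC)c3)O5)O4)[C@H]2CO[Si](C(C)C)(C(C)C)C(C)C)ccc1OCc1ccccc1 | intermediate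
28 | O-benzyl ether of the target at the phenol of unit A | COc1cc(C[C@H]2CO[C@@H](c3cc(OC)c4c(c3)[C@@H](CO)[C@H](c3cc(OC)c5c(c3)[C@H](CO)[C@@H](c3ccc(O)c(OC)c3)O5)O4)[C@H]2CO)ccc1OCc1ccccc1 | intermediate
29 | CNP0395728.1 | COc1cc(C[C@H]2CO[C@@H](c3cc(OC)c4c(c3)[C@@H](CO)[C@H](c3cc(OC)c5c(c3)[C@H](CO)[C@@H](c3ccc(O)c(OC)c3)O5)O4)[C@H]2CO)ccc1O | target

**Step count and risks**
Total step count: 18. Longest linear sequence: 14 steps (1, 2, 4, 5, 6, 7, 8, 12, 13, 14, 15, 16, 17, 18).

Step 5. The two phenoxyl radicals may pair with themselves instead of with each other (homo-coupling of 8, 5–5 or 4-O-5 coupling of 10), coupling may occur at O-4 instead of C-5, the product phenol may be oxidized and coupled again, and the radical of 10 may lose the benzylic C2–H of ring B. The fallback builds ring C on 10 by a carbenoid C–H insertion that needs no radical pairing, and sets out from 10. N-Iodosuccinimide iodinates the only free position ortho to the phenol to give iodophenol F1. Alkylation with 4-acetoxy-3-methoxybenzyl bromide (K2CO3, acetone) gives benzyl ether F2. Pd(PPh3)4-catalysed coupling with methyl diazoacetate (Ag2CO3, Et3N, toluene) gives aryldiazoacetate F3. The antipode of Rh2(PTTL)4 that sets C2 as S (nominally Rh2(R-PTTL)4) catalyses intramolecular 1,5 C–H insertion into the benzylic ether C–H to give cis ester F4. DBU epimerizes C3 to give trans ester F5. LiAlH4 then reduces the ester and both acyl sultams and cleaves the aryl acetate, coming back to the route at 13.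

Step 12. Addition of the hindered, β-branched magnesium enolate to the electron-rich aldehyde may be slow or reversible, with erosion of the anti selectivity or loss of the silyl ether on isolation. The fallback sets out from 21 and 15. The imide is converted into its dibutylboron Z-enolate (Bu2BOTf, iPr2NEt, CH2Cl2, −78 °C) and combined with 15 pre-complexed with Et2AlCl. The open, antiperiplanar transition state of this Lewis-acid-mediated aldol should give the same anti adduct with a free hydroxyl, hydroxy imide F6. Reduction with LiBH4 comes back to the route at 23.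

Step 16. The silyl group may migrate from O9 to the C7 alkoxide, followed by closure through O9, or the hindered secondary alkoxide may close slowly so that the tosylate is lost by elimination. The fallback sets out from 25. TEMPO with PhI(OAc)2 oxidizes the primary alcohol; the hydroxy aldehyde closes to the lactol and is oxidized on to γ-lactone F7, in which the ring oxygen is already on C7 and no alkoxide or sulfonate is involved. DIBAL-H (−78 °C) gives lactol F8, and Et3SiH with BF3·OEt2 (−78 °C) removes the anomeric hydroxyl to come back to the route at 27.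

Further compounds
F1 | step 5 | 5-iodo derivative of 10 (iodine ortho to the phenol of unit C) | O=C(/C=C/c1cc(OC)c2c(c1)[C@@H](C(=O)N3[C@@H]4C[C@H]5CC[C@]4(CS3(=O)=O)C5(C)C)[C@H](c3cc(I)c(O)c(OC)c3)O2)N1[C@@H]2C[C@H]3CC[C@]2(CS1(=O)=O)C3(C)C
F2 | step 5 | 4-acetoxy-3-methoxybenzyl ether of F1 | O=C(/C=C/c1cc(OC)c2c(c1)[C@@H](C(=O)N3[C@@H]4C[C@H]5CC[C@]4(CS3(=O)=O)C5(C)C)[C@H](c3cc(I)c(OCc4ccc(OC(C)=O)c(OC)c4)c(OC)c3)O2)N1[C@@H]2C[C@H]3CC[C@]2(CS1(=O)=O)C3(C)C
F3 | step 5 | methyl aryldiazoacetate from F2 | O=C(/C=C/c1cc(OC)c2c(c1)[C@@H](C(=O)N3[C@@H]4C[C@H]5CC[C@]4(CS3(=O)=O)C5(C)C)[C@H](c3cc(C(=[N+]=[N-])C(=O)OC)c(OCc4ccc(OC(C)=O)c(OC)c4)c(OC)c3)O2)N1[C@@H]2C[C@H]3CC[C@]2(CS1(=O)=O)C3(C)C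
F4 | step 5 | cis methyl ester of ring C (2S,3R at the ester stage) | O=C(/C=C/c1cc(OC)c2c(c1)[C@@H](C(=O)N3[C@@H]4C[C@H]5CC[C@]4(CS3(=O)=O)C5(C)C)[C@H](c3cc(OC)c4c(c3)[C@@H](C(=O)OC)[C@@H](c5ccc(OC(C)=O)c(OC)c5)O4)O2)N1[C@@H]2C[C@H]3CC[C@]2(CS1(=O)=O)C3(C)C
F5 | step 5 | trans methyl ester of ring C (2S,3S at the ester stage) | O=C(/C=C/c1cc(OC)c2c(c1)[C@@H](C(=O)N3[C@@H]4C[C@H]5CC[C@]4(CS3(=O)=O)C5(C)C)[C@H](c3cc(OC)c4c(c3)[C@H](C(=O)OC)[C@@H](c5ccc(OC(C)=O)c(OC)c5)O4)O2)N1[C@@H]2C[C@H]3CC[C@]2(CS1(=O)=O)C3(C)C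
F6 | step 12 | anti-aldol adduct of 21 and 15 with free C7 hydroxyl | COc1cc(C[C@H]([C@H](C(=O)N2[C@H](Cc3ccccc3)COC2=O)[C@@H](O)c4cc(OC)c5c(c4)[C@@H](CO[Si](C(C)C)(C(C)C)C(C)C)[C@H](c6cc(OC)c7c(c6)[C@H](CO[Si](C(C)C)(C(C)C)C(C)C)[C@@H](c8ccc(O[Si](C(C)C)(C(C)C)C(C)C)c(OC)c8)O7)O5)C(=O)OC(C)(C)C)ccc1OCc1ccccc1
F7 | step 16 | all-cis γ-lactone (C9' carbonyl, ring oxygen on C7) | COc1cc(C[C@H]2C(=O)O[C@@H](c3cc(OC)c4c(c3)[C@@H](CO[Si](C(C)C)(C(C)C)C(C)C)[C@H](c3cc(OC)c5c(c3)[C@H](CO[Si](C(C)C)(C(C)C)C(C)C)[C@@H](c3ccc(O[Si](C(C)C)(C(C)C)C(C)C)c(OC)c3)O5)O4)[C@H]2CO[Si](C(C)C)(C(C)C)C(C)C)ccc1OCc1ccccc1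
F8 | step 16 | lactol from F7 (anomeric mixture at C9') | COc1cc(C[C@H]2C(O)O[C@@H](c3cc(OC)c4c(c3)[C@@H](CO[Si](C(C)C)(C(C)C)C(C)C)[C@H](c3cc(OC)c5c(c3)[C@H](CO[Si](C(C)C)(C(C)C)C(C)C)[C@@H](c3ccc(O[Si](C(C)C)(C(C)C)C(C)C)c(OC)c3)O5)O4)[C@H]2CO[Si](C(C)C)(C(C)C)C(C)C)ccc1OCc1ccccc1
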